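Late in these flasks, the less substrate stands, the closer the dissolved partner comes to its saturation value of 30 mM. What you need is how far below that value the substrate holds it earlier, since product forms at a rate first order in each.

| setting | violet | blue | red |
|---|---|---|---|
| substrate | 0.10 M | 0.20 M | 0.40 M |
| gas | 30 mM (held) | 30 mM (held) | 30 mM (held) |
| time | 10 min | 10 min | 10 min |

    partner → decomposed reagent (k1 = 0.036 min⁻¹)
    substrate + partner → product + by-product (k2 = 3.8 M⁻¹ min⁻¹)
    gas ⇌ partner, rate k3*(csat - [partner]) (k3 = 13 min⁻¹, csat = 30 mM)

- at the start none of partner is dissolved
- "hardly changes" means that all values lie within two and a half points (for a concentration: within two and a half percent of the largest)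
- run time (violet): 10 min

1. amount of product at the end, in percent of the substrate charged for violet, blue, red, in this order
2. the course of these numbers from the first flask to the last (falls all the way / rises, then falls / hardly changes / falls, then rises / rises all the way)

Write S and P for the concentrations of substrate and partner, c_sat for the saturation concentration, k_T for the transfer coefficient, k_D for the decomposition constant and k_C for the constant of the product-forming step. Going from the fastest rung down, transfer refills the partner with a half-life of 0.0533 min, far shorter than the half-life of 1.8 min that partner has against the substrate charged in violet, and that in turn is far shorter than the half-life of 19 min of its decomposition in violet. So by about 0.267 min feed and loss balance, k_T(c_sat − P) = (k_D + k_C S)P, and P = k_T c_sat/(k_T + k_D + k_C S). With P nearly steady the substrate decays almost pseudo-first-order, and the held constant, k′ = k_C P taken at the charged S, is the quantity to carry.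

It comes to 0.110 min⁻¹ for violet, a substrate half-life of 6.27 min, then 0.107 min⁻¹ for blue and 0.102 min⁻¹ for red. My row from 1 − exp(−k′t) is 66.9%, 65.8% and 63.9%. That spread of 3 percentage points reads as falling all the way, but S drops from its charge during the run, so the pull on partner is overstated, and more so in red.

The forecast differs from my shape: it gives 67%, 66.4% and 65.1%, course hardly changes, on the grounds that “The spread is 1.9 points, within the 2.5-point limit”.

The flasks give 67.0%, 66.4% and 65.1%, and the course hardly changes.

In violet the product-forming step ran while substrate fell to 57.8% at 5.00 min and 33.0% at 10.0 min, with partner at 0.0294 M and then 0.0296 M, and the held constant's 66.9% stands beside the 67.0% found. In red, with partner at 0.0280 M at 5.00 min and 0.0287 M at 10.0 min, the held constant's 63.9% lies 1.2 points under the 65.1% found.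

Its constants are assumed, and the outcome is calculated.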